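The runs are calculated with constants of no real substance, noise included.

I cannot read the rate asked about directly, because the amount of target it stands at, 0.00600 M, lies below the earliest reading of the zeta run, 0.0230 M. So I compare the epsilon and zeta runs as they stand, in two ways that are not independent, since both use the epsilon reading 0.0342 M.

| flask | starting material | coupling partner | time |
|---|---|---|---|
| zeta | 0.300 M | 0.600 M |  |
| eta | 0.120 M | 0.420 M |  |
| epsilon | 0.600 M | 0.600 M |  |
| alpha | 0.300 M | 0.600 M | 58 min |

| run | time / min | [target] / M |
|---|---|---|
| zeta run | 3.6 | 0.0230 |
| zeta run | 7.2 | 0.0560 |
| zeta run | 11 | 0.0822 |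
| zeta run | 14 | 0.0959 |
| zeta run | 18 | 0.1105 |
| zeta run | 22 | 0.1202 |
| zeta run | 25 | 0.1254 |
| zeta run | 29 | 0.1266 |
| eta run | 3.6 | 0.0108 |
| eta run | 7.2 | 0.0249 |
| eta run | 11 | 0.0376 |
| eta run | 14 | 0.0485 |
| eta run | 18 | 0.0500 |
| eta run | 22 | 0.0566 |
| eta run | 25 | 0.0576 |
| eta run | 29 | 0.0577 |
| epsilon run | 3.6 | 0.0342 |
| epsilon run | 7.2 | 0.0807 |
| epsilon run | 11 | 0.1194 |
| epsilon run | 14 | 0.1411 |
| epsilon run | 18 | 0.1610 |
| epsilon run | 22 | 0.1689 |
| epsilon run | 25 | 0.1748 |
| epsilon run | 29 | 0.1765 |

(standard deviation of a reading: 9 × 10⁻⁴ M)

- Overall: starting material + coupling partner -> target.
- Constant volume, constant temperature.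
- A reading of a species includes what of it is bound.
- An order is taken over about fifteen percent of the charge, up and down.

- apparent order in [starting material] of the starting rate, round the charge of the zeta run (the rate where two percent of its starting material have turned into target) (one fixed amount of target, the same in the runs compared)
- apparent order in [coupling partner] of the starting rate, round the charge of the zeta run (the rate where two percent of its starting material have turned into target)
- target in the alpha run at 58 min, as a share of the starting material charged

The first way compares the readings of the epsilon and zeta runs at one clock time, 3.6 min: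

order = ln(0.0342 M / 0.0230 M) / ln(0.600 M / 0.300 M) = 0.572

The second way compares them at one amount. The zeta run holds 0.0560 M at 7.2 min, and between its readings the epsilon run passes that amount at 5.29 min. I take the ratio of times as the ratio of mean rates:

order = ln(7.2 min / 5.29 min) / ln(0.600 M / 0.300 M) = 0.445

This is my same-amount order: the logarithm of the rate ratio of two flasks at one amount of target, over the logarithm of their charge ratio.

The two ways part, and the clock way cheats, because at 3.6 min the epsilon run holds more target than the zeta run, so it does not compare one amount. I commit to 0.445, a mean over a doubling of the charge.

For the coupling partner, the zeta run passes the eta reading of 0.0249 M at 3.81 min, against 7.2 min in the eta run. Taking out the starting material with 0.445 leaves an order of 0.642.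

The alpha run has the charge of the zeta run, whose last gain is 0.00120 M. Adding that gain once more gives me 42.6%.

The forecast gives 0.55, 0.6 and 43%, on the ground that “The curves scale almost uniformly”.

The flask gives 0.39, 0.47 and 43.4%.

    starting material → intermediate (0.2418 min⁻¹)
    intermediate + coupling partner → target (0.7500 M⁻¹ min⁻¹)
    intermediate → side product (0.03954 min⁻¹)
    coupling partner → lost reagent (0.1020 min⁻¹)
    2 starting material ⇌ idle substrate dimer, settled at all times (24.40 M⁻¹)

At the start of the zeta run, free starting material stood at 0.0688 M of 0.300 M charged, the idle substrate dimer being its resting state, and it fed the intermediate. Meanwhile the intermediate met coupling partner or went to side product, while coupling partner went to lost reagent with a lifetime of 9.80 min. On the simulated rates, the same-amount order of starting material between the zeta and epsilon charges is 0.372, lower than the 0.445 I read from mean rates. Between the eta and zeta charges, with 0.47 taken out for coupling partner, it is 0.441, higher than between the zeta and epsilon charges.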